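The easiest thing to reckon in these flasks is what the coupling partner can pay for, so the charges, readings and questions stand first.

| flask | substrate | coupling partner | protic impurity | free catalyst | remark | time |
|---|---|---|---|---|---|---|
| dawn | 0.50 M | 0.70 equiv | 10 mM | 3.5 mol% | run made earlier |  |
| midnight | 0.50 M | 0.70 equiv | 10 mM | 8 mol% | run made earlier |  |
| spring | 0.50 M | 0.70 equiv | 10 mM | 9.8 mol% | run made earlier |  |
| green | 0.50 M | 0.700 equiv | 10.0 mM | 5 mol% |  | 2.5 d |
| red | 0.50 M | 0.700 equiv | 10.0 mM | 12 mol% |  | 2.5 d |

| run | time / h | target / % | substrate / % |
|---|---|---|---|
| dawn | 3.00 | 2.7 | 78.2 |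
| dawn | 6.00 | 6.8 | 58.9 |
| dawn | 12.0 | 13.3 | 33.9 |
| dawn | 20.0 | 23.5 | 17.5 |
| dawn | 40.0 | 39.3 | 6.8 |
| midnight | 4.00 | 10.4 | 49.0 |
| midnight | 10.0 | 30.2 | 20.2 |
| midnight | 20.0 | 50.7 | 7.2 |
| midnight | 30.0 | 60.0 | 5.5 |
| midnight | 40.0 | 61.9 | 3.3 |
| spring | 3.00 | 8.8 | 51.9 |
| spring | 6.00 | 24.2 | 30.1 |
| spring | 12.0 | 41.0 | 11.9 |
| spring | 20.0 | 56.7 | 5.8 |
| spring | 40.0 | 66.4 | 2.2 |

(readings scatter by 1 percentage point)

- percentages count the substrate that a species holds: one side product counts as two

1. which of the two there is more of at the end, counted by the substrate in each, green (side product / target)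
2. which of the two there is more of at the end, counted by the substrate in each, red (side product / target)
3. final target, as a percentage of the substrate charged, in green
4. final target, as a percentage of the substrate charged, in red

One extreme version of green and red has catalyst so plentiful that the coupling partner, the limiting reagent of this version, ends up as target. As my own assumption, each protic impurity spoils one coupling partner. Then 0.700 equiv of coupling partner, less the ratio [protic impurity]/[substrate] at the charge, leaves 68.0% of the substrate charged. This is the partner ceiling: the target that the coupling partner surviving the protic impurity can pay for.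

The other extreme gains nothing beyond the dawn run, which stands at 39.3% target with less catalyst and less time than green or red.

The place between the extremes is easier to reckon from the fraction left, the share of the ceiling still unfilled at the last reading, 40.0 h:

| run | free catalyst | target | unfilled share |
|---|---|---|---|
| dawn | 3.5 mol% | 39.3% | 42.2% |
| midnight | 8 mol% | 61.9% | 8.97% |
| spring | 9.8 mol% | 66.4% | 2.35% |

Suppose the unfilled share shrinks by a constant factor for each equal amount of loading times time. Green holds 2.14 times the dawn amount, so raising the dawn share to that power gives 57.3% target. Red holds 5.14 times the dawn amount, which gives 67.2%. The rule gives midnight 58.5%, below its reading.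

The forecast puts target ahead in green and target ahead in red, with 55% target in green and 69% in red: “Red: capped by partner at 70, so about 69.” Its green lies below my figure and its red above it.

Green gives 56.9% target against 36.6% side product, and red gives 67.9% against 22.1%.

    substrate + free catalyst ⇌ free catalyst + open intermediate (K = 3.00, k = 0.00130 M⁻¹ s⁻¹)
    free catalyst + open intermediate ⇌ catalyst intermediate (K = 2.10 M⁻¹, k = 0.00110 M⁻¹ s⁻¹)
    coupling partner + catalyst intermediate → free catalyst + target (k = 0.00750 M⁻¹ s⁻¹)
    substrate + open intermediate → side product (k = 5.10 × 10⁻⁵ M⁻¹ s⁻¹)
    coupling partner + protic impurity → quenched reagent (k = 0.00630 M⁻¹ s⁻¹)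

Red ends 11 percentage points above green, and the main reason is the difference in loading of free catalyst; the largest single effect within that gap is the path from substrate + open intermediate to side product, without which the gap is 0.3 points. Red stands at the partner ceiling of 68.0%. By 2.50 d its coupling partner is down to 0.0831% of its charge, and its 10.0 mM of protic impurity has become 0.0100 M of quenched reagent, one for one. The same flask with 0.420 equiv of coupling partner has a ceiling of 40.0%, and it ends with 0% of its coupling partner left and 40.0% target.

(All runs are simulated for an exercise, and the scatter is random.)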